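(The numbers in the tables come from a simulation for an exercise; the scatter is artificial.)

4 questions stand on Saturday's flask, and I answer them with one number.

| flask | solid substrate | second substrate | capture agent | free catalyst | temperature | remark | time |
|---|---|---|---|---|---|---|---|
| Saturday's | 20 mM | 1 equiv | 1 mM | 0.5 mol% | 5 °C | the very flask that is asked about, followed so far |  |
| Monday's | 20 mM | 1 equiv | 1 mM | 0.5 mol% | −10 °C | run made earlier |  |
| flask | 20 mM | 1.00 equiv | 1.00 mM | 0.5 mol% | 5 °C |  | 25 min |

| run | time / min | target / % |
|---|---|---|
| Saturday's | 4.00 | 16.9 |
| Saturday's | 8.00 | 19.2 |
| Saturday's | 12.0 | 17.0 |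
| Saturday's | 15.0 | 15.5 |
| Monday's | 8.00 | 9.4 |
| Monday's | 15.0 | 9.3 |
| Monday's | 25.0 | 10.3 |
| Monday's | 30.0 | 9.1 |

(readings scatter by 1 percentage point)

1. target, in percent of the solid substrate first charged, at 25 min
2. which option adds most target ("none" when 2 percentage points or less is all one gets) (noon / spring / summer / winter / none)
3. target present, with what was taken out counted in, in percent of the solid substrate first charged, after spring
4. target present, with what was taken out counted in, in percent of the solid substrate first charged, after winter

- noon: at 25 min add free catalyst, 50.0% of the amount charged, then wait 12 min
- spring: at 25 min take out 90% of the target then present, then wait 12 min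
- summer: change nothing and wait 12 min more
- winter: at 25 min raise the temperature by 10 K, then wait 12 min

- as a solid, counted per litre of solution: solid substrate
- target that was removed still counts
- at the start none of the solid substrate is in solution
- additions bring no volume worth counting

I read Saturday's run as a level with a mean of 17.2%, and Monday's colder run as a lower level. The catalyst charge is 0.100 mM and the capture agent charge is ten times that, so target that stands still so far below its charge looks to me like a stopped catalyst. So I count the turnover budget (a turnover number), the target made per catalyst charged: 34.3.

Now I turn the settings by hand. In summer, waiting adds nothing in my reckoning, as the level stands by the first reading at 4.00 min, so I expect 17.2% at 25 min. In spring, taking out target gives a stopped catalyst nothing to do, so the total stays at the level. In winter, warming likewise acts on a stopped catalyst, so I expect no gain. At noon, new catalyst brings a new budget, and half the charge should add 8.6 percentage points. My choice is noon.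

The forecast differs: 12.5% now, spring as best, 20% after spring and 12% after winter. On catalyst it says: “Extra catalyst or waiting won't help.”

The flask gives 17.3% now and noon as best, with 18 points against 0 points for spring, 0 points for summer and 0 points for winter. It stands at 17.3% after spring and 17.3% after winter.

    starting material + free catalyst ⇌ catalyst intermediate A (K = 12000 L mol⁻¹, k = 470 L mol⁻¹ s⁻¹, Ea = 42.0 kJ mol⁻¹, ΔH = −2.00 kJ mol⁻¹)
    catalyst intermediate A → free catalyst + target (k = 200 s⁻¹, Ea = 59.0 kJ mol⁻¹)
    second substrate + free catalyst ⇌ catalyst intermediate B (K = 76.0 L mol⁻¹, k = 600 L mol⁻¹ s⁻¹, Ea = 37.0 kJ mol⁻¹, ΔH = −28.0 kJ mol⁻¹)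
    catalyst intermediate B → free catalyst + second product (k = 12.0 s⁻¹, Ea = 62.0 kJ mol⁻¹)
    catalyst intermediate B + capture agent → trapped intermediate (k = 240 L mol⁻¹ s⁻¹, Ea = 38.0 kJ mol⁻¹)
    solid substrate ⇌ starting material, rate k6*(cs6 - [starting material]) while solid is left; crystals form when [starting material] > cs6 (solubility = 13.0 mM, k = 0.160 s⁻¹)
    (constants at 5 °C)

The main reason for the stop is the path from catalyst intermediate B + capture agent to trapped intermediate: the same flask without that path reaches 100% at 25 min. At 25.0 min the flask holds 100% of its catalyst as trapped intermediate, with 90.0% of the capture agent left. My noon figure has the right direction but is about half of the computed gain.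

In the neighbour flask with 50 mM of solid substrate, c(starting material) stands at the same 13.0 mM, while the second substrate charge is 2.50 times that of Saturday's flask. Taking the budget to follow c(starting material) over c(second substrate), like a selectivity factor, I shrink it by that ratio to 13.7, which gives 6.86% of that flask's charge; the computed result is 6.69%.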